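**Plan**
- Retrosynthesis: the three esters go last; C8–O and C9–O are cut back to a C8=C9 alkene, C1=O to an allylic CH2, and the C7 carbinol to a C7 enone derived from a 7,9-dione.
- The cyclobutane is cut at C4–C10 (enolate alkylation); the seven-membered ring is then cut at C7–C8 and C9–C10, the C8–C9 unit leaving as dichloroketene.
- This works because C7 (oxygen-bearing, next to quaternary C6) and C10 (methyl-bearing) can be joined for a time as the enol-ether carbons of a cyclopentanone (ring C5–C6–C7–C10–C11). Ketene [2+2] gives a bicyclo[3.2.0]heptanone, and retro-aldol cleavage of its C7–C10 bond turns the five-membered ring into the seven-membered ring C5–C11.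
- Forward ring order: Diels–Alder (cyclohexene fused to cyclopentanone), carbonyl transposition with the C10 methyl carbon, ketene ring expansion, cyclobutane closure to the bicyclo[3.1.1]heptene, then oxygenation and acylation; one batch of angelic mixed anhydride serves both angeloylations.
- Stereochemistry: C5/C11 from the catalytic asymmetric Diels–Alder; C4 from convex-face allylic hydroxylation followed by SN2 inversion; C10 from the ring closure; C7 from CBS reduction (reagent control); C8/C9 from osmylation anti to C7–O.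

Key step: step 8

Remark on the chemistry (assumption): locants C1–C11 are those of the longipinane skeleton of the target (C1 ketone, C2=C3, bridgeheads C4 and C11, one-carbon bridges C5 and C10, C6 gem-dimethyl, C7–C9 oxygenated); angeloyl = (Z)-2-methylbut-2-enoyl. C10 in 15–17 and C9 in 19–21 are epimer mixtures of no consequence (left open in the SMILES). The oxygen-bearing carbon of 6–8 (future C7) is drawn as the expected convex-face epimer and is erased in step 6.

**Step 1**
Reactants: 1 4,4-dimethylcyclopent-2-en-1-one; 2 isoprene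
Product: 3 (3aS,7aR)-3,3,5-trimethyl-2,3,3a,4,7,7a-hexahydro-1H-inden-1-one
Conditions: (R)-B-(o-tolyl)oxazaborolidine from (R)-α,α-diphenylprolinol (10 mol %), AlBr3 (8 mol %), CH2Cl2, −40 → −20 °C
Reagents that add atoms: none
Why: Lewis-acid-catalysed Diels–Alder reaction of a dienophile/diene pair known to give the cis-fused "para" adduct under aluminium halide catalysis, in which the cationic chiral oxazaborolidine shields one enone face so that C5 and C11 are set together by suprafacial addition (the antipodal catalyst is used should the facial sense prove opposite).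

**Step 2**
Reactants: 3 (3aS,7aR)-3,3,5-trimethyl-2,3,3a,4,7,7a-hexahydro-1H-inden-1-one
Product: 4 (3aS,4S,7aR)-4-hydroxy-3,3,5-trimethyl-2,3,3a,4,7,7a-hexahydro-1H-inden-1-one
Conditions: SeO2 (0.5 equiv), t-BuOOH, CH2Cl2, 20 °C
Reagents that add atoms: tert-butyl hydroperoxide CC(C)(C)OO
Why: Selenium dioxide allylic hydroxylation (ene reaction, then [2,3]-sigmatropic shift) should take place at the ring methylene on the more substituted alkene carbon (C4) and on the convex face, placing the hydroxyl cis to H-3a.

**Step 3**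
Reactants: 4 (3aS,4S,7aR)-4-hydroxy-3,3,5-trimethyl-2,3,3a,4,7,7a-hexahydro-1H-inden-1-one
Product: 5 4-O-triethylsilyl ether of 4
Conditions: Et3SiCl, imidazole, DMF, 0 °C
Reagents that add atoms: chlorotriethylsilane CC[Si](Cl)(CC)CC
Why: Routine silylation protects the allylic alcohol against the oxidation in step 6 and touches no stereocentre.

**Step 4**
Reactants: 5 4-O-triethylsilyl ether of 4
Product: 6 4-(triethylsilyloxy)-2-(trimethylsilyloxy)-3,3,5-trimethyl-2,3,3a,4,7,7a-hexahydro-1H-inden-1-one
Conditions: KN(SiMe3)2, THF, −78 °C; 2-(phenylsulfonyl)-3-phenyloxaziridine, −78 °C; then Me3SiCl, −78 → 0 °C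
Reagents that add atoms: 2-(phenylsulfonyl)-3-phenyloxaziridine O=S(=O)(N1OC1c1ccccc1)c1ccccc1; chlorotrimethylsilane C[Si](C)(C)Cl
Why: Kinetic deprotonation at the α-methylene (future C7), electrophilic enolate hydroxylation by the N-sulfonyloxaziridine on the convex face and in-situ O-silylation should install the C7 oxygen (the new centre is lost again in step 6).

**Step 5**
Reactants: 6 4-(triethylsilyloxy)-2-(trimethylsilyloxy)-3,3,5-trimethyl-2,3,3a,4,7,7a-hexahydro-1H-inden-1-one
Product: 8 1-methylene-4-(triethylsilyloxy)-3,3,5-trimethyl-2,3,3a,4,7,7a-hexahydro-1H-inden-2-ol, via bis-silyl ether 7 (not isolated)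
Conditions: Ph3PCH3Br, KOt-Bu, THF, 0 → 50 °C; then K2CO3, MeOH, 0 °C
Reagents that add atoms: methyltriphenylphosphonium bromide C[P+](c1ccccc1)(c1ccccc1)c1ccccc1.[Br-]
Why: Wittig methylenation of the ketone brings in the future C10 methyl carbon, and mild methanolysis removes only the labile trimethylsilyl ether.

**Step 6**
Reactants: 8 1-methylene-4-(triethylsilyloxy)-3,3,5-trimethyl-2,3,3a,4,7,7a-hexahydro-1H-inden-2-ol
Product: 9 1-methylene-4-(triethylsilyloxy)-3,3,5-trimethyl-1,3,3a,4,7,7a-hexahydro-2H-inden-2-one
Conditions: DMP, NaHCO3, CH2Cl2, 0 → 20 °C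
Reagents that add atoms: none
Why: Periodinane oxidation of the secondary allylic alcohol completes the 1,2-carbonyl transposition, so that the ketone now sits at C7 between the quaternary C6 and C10.

**Step 7**
Reactants: 9 1-methylene-4-(triethylsilyloxy)-3,3,5-trimethyl-1,3,3a,4,7,7a-hexahydro-2H-inden-2-one
Product: 10 1,3,3,5-tetramethyl-2,4-bis(triethylsilyloxy)-3a,4,7,7a-tetrahydro-3H-indene
Conditions: Et3SiH, RhCl(PPh3)3 (2 mol %), THF, 50 °C
Reagents that add atoms: triethylsilane CC[SiH](CC)CC
Why: Rhodium-catalysed 1,4-hydrosilylation of the s-cis-locked exocyclic enone should deliver hydride to the methylene carbon and silicon to oxygen, giving regiospecifically the tetrasubstituted C7=C10 silyl enol ether with the C10 methyl in place.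

**Step 8**
Reactants: 10 1,3,3,5-tetramethyl-2,4-bis(triethylsilyloxy)-3a,4,7,7a-tetrahydro-3H-indene; 11 dichloroacetyl chloride
Product: 13 2,2-dichlorocyclobutanone fused across C7–C10 (C8Cl2 and C9=O; C7–OSiEt3 and C10–CH3 at the cis ring fusion; cyclobutanone on the face of H-5 and H-11), via dichloroketene 12 (not isolated)
Conditions: 11 (1.5 equiv, slow addition), Et3N, hexane, 25 °C
Reagents that add atoms: none
Why: Triethylamine dehydrochlorinates 11 to dichloroketene 12, whose electrophilic carbonyl carbon (C9) is attacked by the nucleophilic enol-ether carbon C10 while C8 closes onto the oxygen-bearing C7, an asynchronous [2+2] ketene–alkene cycloaddition. The closest known reaction type is the dichloroketene/silyl enol ether cycloaddition used for the two-carbon ring expansion of cyclopentanones to cycloheptane-1,3-diones. One ring is closed, the four-membered cyclobutanone C7–C8–C9–C10, by cycloaddition and necessarily cis-fused to the five-membered ring. The new stereocentres C7 and C10 result from suprafacial addition to the convex face of the cis-hydrindene; both are erased when the temporary C7–C10 bond is cleaved in step 9, and C10 is set for good in step 11. The step needs regioselectivity, secured by the polarity match (C=O carbon to C10, CCl2 carbon to C7–OSi), and chemoselectivity for the enol ether over the trisubstituted ring alkene, secured by the much higher nucleophilicity of the enol ether and a small excess of ketene. The event is possible because C7 and C10 are held together as the two enol-ether carbons of the five-membered ring C5–C6–C7–C10–C11, so that the C8–C9 unit enters between them and the seven-membered ring C5–C11 appears once the C7–C10 bond is released.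

**Step 9**
Reactants: 13 2,2-dichlorocyclobutanone fused across C7–C10
Product: 15 4-hydroxy-3,5,5,9-tetramethyl-1,4,4a,5,9,9a-hexahydro-6H-benzo[7]annulene-6,8(7H)-dione (cis-fused; 4-OH cis to H-4a), via dechlorinated cyclobutanone 14 (not isolated)
Conditions: Zn, AcOH, i-PrOH/H2O, 0 → 20 °C; then AcOH/H2O, 80 °C
Reagents that add atoms: none
Why: Zinc dechlorination followed by acid desilylation should trigger retro-aldol cleavage of the strained C7–C10 fusion bond of the β-hydroxy cyclobutanone (two-carbon ring expansion to the cycloheptane-1,3-dione) and at the same time hydrolyse the allylic silyl ether.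

**Step 10**
Reactants: 15 4-hydroxy-3,5,5,9-tetramethyl-1,4,4a,5,9,9a-hexahydro-6H-benzo[7]annulene-6,8(7H)-dione
Product: 16 7,7-(propane-1,3-diyldithio) derivative of 15 (spiro-1,3-dithiane on C8)
Conditions: TsS(CH2)3STs, KOAc, EtOH, reflux
Reagents that add atoms: trimethylene dithiotosylate Cc1ccc(cc1)S(=O)(=O)SCCCSS(=O)(=O)c1ccc(C)cc1
Why: Double sulfenylation of the active methylene of the 1,3-dione blocks C8, leaving C10 as the only enolisable position of the seven-membered ring.

**Step 11**
Reactants: 16 7,7-(propane-1,3-diyldithio) derivative of 15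
Product: 18 8,8-(propane-1,3-diyldithio)longipin-2-ene-7,9-dione, via allylic mesylate 17 (not isolated)
Conditions: MsCl, Et3N, CH2Cl2, −30 °C; then KN(SiMe3)2 (1.1 equiv), THF, −78 → 0 °C
Reagents that add atoms: none
Why: Intramolecular enolate C-alkylation (4-exo-tet), the reaction type used to close nopinone-type bicyclo[3.1.1]heptanones; the C9/C10 enolate should displace the allylic mesylate at C4 from the opposite face with inversion (O-alkylation is geometrically excluded because the enolate oxygen is trans to C11), so that the cis ring fusion and the SN2 trajectory fix C4 and the quaternary C10 as in the target.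

**Step 12**
Reactants: 18 8,8-(propane-1,3-diyldithio)longipin-2-ene-7,9-dione
Product: 19 9-hydroxy-8,8-(propane-1,3-diyldithio)longipin-2-en-7-one
Conditions: NaBH4, MeOH/CH2Cl2, −40 °C
Reagents that add atoms: none
Why: Hydride reduction is expected at the more accessible carbonyl C9, whose neighbour C10 is tied back in the cyclobutane, rather than at C7, which is shielded on both faces by the geminal methyls on C6; the carbinol configuration is immaterial.

**Step 13**
Reactants: 19 9-hydroxy-8,8-(propane-1,3-diyldithio)longipin-2-en-7-one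
Product: 20 9-hydroxylongipin-2-en-7-one
Conditions: skeletal nickel (Ni, W-2 grade, washed neutral), EtOH, 20 °C
Reagents that add atoms: none
Why: Reductive desulfurisation of the dithioketal returns the C8 methylene without touching the trisubstituted alkene.

**Step 14**
Reactants: 20 9-hydroxylongipin-2-en-7-one
Product: 22 longipina-2,8-dien-7-one, via β-mesyloxy ketone 21 (not isolated)
Conditions: MsCl, Et3N, CH2Cl2, 0 °C; then DBU, 20 °C
Reagents that add atoms: none
Why: Mesylation and E1cB elimination of the β-hydroxy ketone can only give the C8=C9 enone conjugated with the C7 carbonyl, since C6 and C10 are quaternary.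

**Step 15**
Reactants: 22 longipina-2,8-dien-7-one
Product: 23 (7R)-longipina-2,8-dien-7-ol
Conditions: (S)-2-methyl-CBS-oxazaborolidine (20 mol %), catecholborane, toluene, −78 °C
Reagents that add atoms: none
Why: CBS reduction under reagent control, with quaternary C6 as the large and vinylic C8 as the small substituent, should give the (7R) allylic alcohol, which has the C7–O orientation of the target, while catecholborane leaves the ring alkene alone.

**Step 16**
Reactants: 24 angelic acid
Product: 25 angelic 2,4,6-trichlorobenzoic anhydride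
Conditions: 2,4,6-Cl3C6H2COCl (1.0 equiv), Et3N (1.05 equiv), toluene, 0 → 20 °C; Et3NHCl filtered off under argon; filtrate kept as a toluene stock solution for steps 17 and 21
Reagents that add atoms: 2,4,6-trichlorobenzoyl chloride O=C(Cl)c1c(Cl)cc(Cl)cc1Cl
Why: Acylation of triethylammonium angelate by the hindered aroyl chloride (Yamaguchi mixed-anhydride activation) should give an anhydride that can be filtered from the ammonium salt and stored in solution, in which only the unhindered angeloyl carbonyl is open to attack and the Z geometry is retained because no nucleophilic catalyst is present.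

**Step 17**
Reactants: 23 (7R)-longipina-2,8-dien-7-ol; 25 angelic 2,4,6-trichlorobenzoic anhydride
Product: 26 (7R)-longipina-2,8-dien-7-yl angelate
Conditions: 25 (1.5 equiv, toluene solution), toluene, 80 °C
Reagents that add atoms: none
Why: Mixed-anhydride (Yamaguchi-type) esterification, chosen for angelates because thermal acyl transfer from the preformed anhydride outruns Z-to-E isomerisation; the carbinol centre is not touched.

**Step 18**
Reactants: 26 (7R)-longipina-2,8-dien-7-yl angelate
Product: 27 7-angeloyloxylongipina-2,8-dien-1-one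
Conditions: Rh2(caprolactamate)4 (1 mol %), t-BuOOH (70 % aq.), K2CO3, CH2Cl2, 20 °C
Reagents that add atoms: tert-butyl hydroperoxide CC(C)(C)OO
Why: Allylic oxidation of the α-pinene-like trisubstituted alkene at its only ring methylene (C1; C4 is a bridgehead), the pinene-to-verbenone type of transformation, should give the enone, the hindered C7–H and the electron-poor angelate being less prone to hydrogen abstraction.

**Step 19**
Reactants: 27 7-angeloyloxylongipina-2,8-dien-1-one
Product: 28 7-angeloyloxy-8,9-dihydroxylongipin-2-en-1-one (8,9-cis-diol trans to the 7-ester)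
Conditions: OsO4 (5 mol %), N-methylmorpholine N-oxide, acetone/H2O, 20 °C
Reagents that add atoms: N-methylmorpholine N-oxide C[N+]1([O-])CCOCC1; water O
Why: Catalytic osmium tetroxide dihydroxylation of the only electron-rich alkene left (C8=C9), suprafacial and anti to the allylic C7 acyloxy group, sets C8 and C9 cis to each other and trans to C7–O.

**Step 20**
Reactants: 28 7-angeloyloxy-8,9-dihydroxylongipin-2-en-1-one
Product: 29 8-acetoxy-7-angeloyloxy-9-hydroxylongipin-2-en-1-one
Conditions: Ac2O (1.1 equiv), pyridine, DMAP (cat.), CH2Cl2, −20 °C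
Reagents that add atoms: acetic anhydride CC(=O)OC(C)=O
Why: Selective acylation of the less hindered C8 hydroxyl, the C9 hydroxyl being neopentylic (next to quaternary C10) and much slower.

**Step 21**
Reactants: 29 8-acetoxy-7-angeloyloxy-9-hydroxylongipin-2-en-1-one; 25 angelic 2,4,6-trichlorobenzoic anhydride
Product: 30 (4R,5S,7S,8R,9S,10R,11R)-8-acetoxy-7,9-bis(angeloyloxy)longipin-2-en-1-one
Conditions: 25 (3 equiv, toluene solution from step 16), toluene, 90 °C
Reagents that add atoms: none
Why: The same mixed-anhydride esterification acylates the remaining hindered C9 hydroxyl without changing any stereocentre and completes the target.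

**Compound list**
1 | 4,4-dimethylcyclopent-2-en-1-one | O=C1C=CC(C)(C)C1 | starting material
2 | isoprene | C=CC(C)=C | starting material
3 | (3aS,7aR)-3,3,5-trimethyl-2,3,3a,4,7,7a-hexahydro-1H-inden-1-one | C1C(=O)[C@@H]2CC=C(C)C[C@@H]2C1(C)C | intermediate
4 | (3aS,4S,7aR)-4-hydroxy-3,3,5-trimethyl-2,3,3a,4,7,7a-hexahydro-1H-inden-1-one | C1C(=O)[C@@H]2CC=C(C)[C@@H](O)[C@@H]2C1(C)C | intermediate
5 | 4-O-triethylsilyl ether of 4 | C1C(=O)[C@@H]2CC=C(C)[C@@H](O[Si](CC)(CC)CC)[C@@H]2C1(C)C | intermediate
6 | 4-(triethylsilyloxy)-2-(trimethylsilyloxy)-3,3,5-trimethyl-2,3,3a,4,7,7a-hexahydro-1H-inden-1-one | C[Si](C)(C)O[C@H]1C(=O)[C@@H]2CC=C(C)[C@@H](O[Si](CC)(CC)CC)[C@@H]2C1(C)C | intermediate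
7 | 1-methylene analogue of 6 (bis-silyl ether) | C[Si](C)(C)O[C@H]1C(=C)[C@@H]2CC=C(C)[C@@H](O[Si](CC)(CC)CC)[C@@H]2C1(C)C | intermediate (not isolated)
8 | 1-methylene-4-(triethylsilyloxy)-3,3,5-trimethyl-2,3,3a,4,7,7a-hexahydro-1H-inden-2-ol | O[C@H]1C(=C)[C@@H]2CC=C(C)[C@@H](O[Si](CC)(CC)CC)[C@@H]2C1(C)C | intermediate
9 | 1-methylene-4-(triethylsilyloxy)-3,3,5-trimethyl-1,3,3a,4,7,7a-hexahydro-2H-inden-2-one | O=C1C(=C)[C@@H]2CC=C(C)[C@@H](O[Si](CC)(CC)CC)[C@@H]2C1(C)C | intermediate
10 | 1,3,3,5-tetramethyl-2,4-bis(triethylsilyloxy)-3a,4,7,7a-tetrahydro-3H-indene | CC[Si](CC)(CC)OC1=C(C)[C@@H]2CC=C(C)[C@@H](O[Si](CC)(CC)CC)[C@@H]2C1(C)C | intermediate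
11 | dichloroacetyl chloride | ClC(Cl)C(Cl)=O | starting material
12 | dichloroketene | ClC(Cl)=C=O | intermediate (not isolated)
13 | 2,2-dichlorocyclobutanone fused across C7–C10 of 10 | CC[Si](CC)(CC)O[C@]12C(Cl)(Cl)C(=O)[C@@]1(C)[C@@H]3CC=C(C)[C@@H](O[Si](CC)(CC)CC)[C@@H]3C2(C)C | intermediate
14 | dechlorinated cyclobutanone | CC[Si](CC)(CC)O[C@]12CC(=O)[C@@]1(C)[C@@H]3CC=C(C)[C@@H](O[Si](CC)(CC)CC)[C@@H]3C2(C)C | intermediate (not isolated)
15 | 4-hydroxy-3,5,5,9-tetramethyl-1,4,4a,5,9,9a-hexahydro-6H-benzo[7]annulene-6,8(7H)-dione | O=C1CC(=O)C(C)[C@@H]2CC=C(C)[C@@H](O)[C@@H]2C1(C)C | intermediate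
16 | 7,7-(propane-1,3-diyldithio) derivative of 15 | O=C1C2(SCCCS2)C(=O)C(C)[C@@H]3CC=C(C)[C@@H](O)[C@@H]3C1(C)C | intermediate
17 | 4-O-mesylate of 16 | O=C1C2(SCCCS2)C(=O)C(C)[C@@H]3CC=C(C)[C@@H](OS(C)(=O)=O)[C@@H]3C1(C)C | intermediate (not isolated)
18 | 8,8-(propane-1,3-diyldithio)longipin-2-ene-7,9-dione | O=C1C2(SCCCS2)C(=O)[C@@]3(C)[C@@H]4CC=C(C)[C@H]3[C@@H]4C1(C)C | intermediate
19 | 9-hydroxy-8,8-(propane-1,3-diyldithio)longipin-2-en-7-one | O=C1C2(SCCCS2)C(O)[C@@]3(C)[C@@H]4CC=C(C)[C@H]3[C@@H]4C1(C)C | intermediate
20 | 9-hydroxylongipin-2-en-7-one | O=C1CC(O)[C@@]2(C)[C@@H]3CC=C(C)[C@H]2[C@@H]3C1(C)C | intermediate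
21 | 9-mesyloxylongipin-2-en-7-one | O=C1CC(OS(C)(=O)=O)[C@@]2(C)[C@@H]3CC=C(C)[C@H]2[C@@H]3C1(C)C | intermediate (not isolated)
22 | longipina-2,8-dien-7-one | O=C1C=C[C@@]2(C)[C@@H]3CC=C(C)[C@H]2[C@@H]3C1(C)C | intermediate
23 | (7R)-longipina-2,8-dien-7-ol | O[C@@H]1C=C[C@@]2(C)[C@@H]3CC=C(C)[C@H]2[C@@H]3C1(C)C | intermediate
24 | angelic acid | C/C=C(/C)C(O)=O | starting material
25 | angelic 2,4,6-trichlorobenzoic anhydride | C/C=C(/C)C(=O)OC(=O)c1c(Cl)cc(Cl)cc1Cl | intermediate
26 | (7R)-longipina-2,8-dien-7-yl angelate | C/C=C(/C)C(=O)O[C@@H]1C=C[C@@]2(C)[C@@H]3CC=C(C)[C@H]2[C@@H]3C1(C)C | intermediate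
27 | 7-angeloyloxylongipina-2,8-dien-1-one | C/C=C(/C)C(=O)O[C@@H]1C=C[C@@]2(C)[C@@H]3C(=O)C=C(C)[C@H]2[C@@H]3C1(C)C | intermediate
28 | 7-angeloyloxy-8,9-dihydroxylongipin-2-en-1-one | C/C=C(/C)C(=O)O[C@@H]1[C@@H](O)[C@@H](O)[C@@]2(C)[C@@H]3C(=O)C=C(C)[C@H]2[C@@H]3C1(C)C | intermediate
29 | 8-acetoxy-7-angeloyloxy-9-hydroxylongipin-2-en-1-one | C/C=C(/C)C(=O)O[C@@H]1[C@@H](OC(C)=O)[C@@H](O)[C@@]2(C)[C@@H]3C(=O)C=C(C)[C@H]2[C@@H]3C1(C)C | intermediate
30 | (4R,5S,7S,8R,9S,10R,11R)-8-acetoxy-7,9-bis(angeloyloxy)longipin-2-en-1-one | C/C=C(/C)C(=O)O[C@@H]1[C@@H](OC(C)=O)[C@@H](OC(=O)/C(C)=C\C)[C@@]2(C)[C@@H]3C(=O)C=C(C)[C@H]2[C@@H]3C1(C)C | target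

Total step count: 21. Longest linear sequence: 20 steps (steps 1–15 and 17–21, from 1); step 16 is a one-step side branch from 24.

**Steps most likely to fail**

Step 11 (cyclobutane closure). The hindered tertiary enolate may not reach the secondary allylic carbon, so that 1,4-elimination of the mesylate to a diene or SN2′ attack at C2 takes over. Fallback: starting from 16, the alcohol is converted (ClCO2Me, pyridine, CH2Cl2, 0 °C) into the allylic methyl carbonate of 16 F1, and the bond is made by intramolecular Tsuji–Trost alkylation under neutral conditions (Pd(PPh3)4, zerovalent palladium, THF, 60 °C). Ionisation with inversion places palladium on the face that carries C10, the liberated methoxide forms the unstabilised ketone enolate, and inner-sphere C–C reductive elimination on that face should deliver 18, where the route is rejoined.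

Step 12 (differentiation of the two carbonyls). The hydride may discriminate poorly between C9 and C7 or attack C7. Fallback: starting from 18, the regioisomeric carbinol formed under the same borohydride conditions, 7-hydroxy-8,8-(propane-1,3-diyldithio)longipin-2-en-9-one F2, is used rather than discarded. Desulfurisation (skeletal nickel, EtOH) gives 7-hydroxylongipin-2-en-9-one F3. Its C9 ketone, which can enolise only toward C8, is converted (KN(SiMe3)2, 2.1 equiv, then PhNTf2, 1.05 equiv, THF, −78 °C; the hindered C7 alkoxide is expected to resist the mild triflimide) into 7-hydroxylongipina-2,8-dien-9-yl trifluoromethanesulfonate F4. Palladium-catalysed formate reduction (Pd(OAc)2, divalent palladium, PPh3, HCO2H, Et3N, DMF, 60 °C) gives longipina-2,8-dien-7-ol F5 as a C7 epimer mixture, and MnO2 oxidation of this allylic alcohol returns to the route at 22.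

Step 1 (asymmetric Diels–Alder). The β-carbon of the dienophile is flanked by a quaternary centre, so slow turnover and loss of facial control by background reaction are possible. Fallback: starting from 1 and 2, the cycloaddition is run with AlCl3 in toluene to give racemic material, that is 3 together with its enantiomer (3aR,7aS)-3,3,5-trimethyl-2,3,3a,4,7,7a-hexahydro-1H-inden-1-one F6. Step 2 is carried out on this racemate to give 4 together with its enantiomer (3aR,4R,7aS)-4-hydroxy-3,3,5-trimethyl-2,3,3a,4,7,7a-hexahydro-1H-inden-1-one F7. Kinetic resolution by lipase-catalysed acetylation (Candida antarctica lipase B or another lipase selected by screening for acylation of the unwanted antipode, vinyl acetate, hexane, 30 °C) should convert the unwanted enantiomer into the 4-O-acetate of the enantiomer of 4 F8 and leave 4, which is separated by chromatography and with which the route is rejoined.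

**Further compounds**
F1 | step 11 | allylic methyl carbonate of 16 | O=C1C2(SCCCS2)C(=O)C(C)[C@@H]3CC=C(C)[C@@H](OC(=O)OC)[C@@H]3C1(C)C
F2 | step 12 | 7-hydroxy-8,8-(propane-1,3-diyldithio)longipin-2-en-9-one | OC1C2(SCCCS2)C(=O)[C@@]3(C)[C@@H]4CC=C(C)[C@H]3[C@@H]4C1(C)C
F3 | step 12 | 7-hydroxylongipin-2-en-9-one | OC1CC(=O)[C@@]2(C)[C@@H]3CC=C(C)[C@H]2[C@@H]3C1(C)C
F4 | step 12 | 7-hydroxylongipina-2,8-dien-9-yl trifluoromethanesulfonate | OC1C=C(OS(=O)(=O)C(F)(F)F)[C@@]2(C)[C@@H]3CC=C(C)[C@H]2[C@@H]3C1(C)C
F5 | step 12 | longipina-2,8-dien-7-ol (C7 epimer mixture) | OC1C=C[C@@]2(C)[C@@H]3CC=C(C)[C@H]2[C@@H]3C1(C)C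
F6 | step 1 | (3aR,7aS)-3,3,5-trimethyl-2,3,3a,4,7,7a-hexahydro-1H-inden-1-one (enantiomer of 3) | C1C(=O)[C@H]2CC=C(C)C[C@H]2C1(C)C
F7 | step 1 | (3aR,4R,7aS)-4-hydroxy-3,3,5-trimethyl-2,3,3a,4,7,7a-hexahydro-1H-inden-1-one (enantiomer of 4) | C1C(=O)[C@H]2CC=C(C)[C@H](O)[C@H]2C1(C)C
F8 | step 1 | 4-O-acetate of the enantiomer of 4 | C1C(=O)[C@H]2CC=C(C)[C@H](OC(C)=O)[C@H]2C1(C)C
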